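# Proposed synthesis of CNP0253650.1 (34) by a quinone monoketal Diels–Alder route

Labdane numbering is used throughout: ring A is C1–C5 with C10, ring B is C5–C10, C17 is the methyl on C8, C20 the methyl on C10, and C11–C16 the side chain.

Route in outline: 1 → 2; 3 → 4; 2 + 4 → 5 → 6 → 8 → 10 → 11 → 12 → 13 → 14 → 16 → 17 → 19 → 20 → 21 → 22 → 25; 26 → 27 → 28 → 29; 29 + 27 → 32; 25 + 32 → 33 → 34. Compounds 7, 9, 15, 18, 23, 24, 30 and 31 are formed and consumed in the flask.

## Analysis of the target

Compound 34 is the C15 ester of an ent-labdane diol, (3R,5S,9R,10S)-labda-7,13E-diene-3,15-diol, with 32-hydroxydotriacontanoic acid. The core is a trans-fused decalin: ring A carries the equatorial C3 hydroxyl and the C4 gem-dimethyl group, ring B the trisubstituted C7=C8 olefin, the C8 methyl and the C9 side chain. The four stereocentres are related as follows: H5 is anti to the C20 methyl, and the C9 chain and the C3 hydroxyl lie on the same face as C20. The absolute configuration is antipodal to the common labdanes, so it has to be created, not bought. The sensitive groups are the primary allylic ester, which must survive the unmasking of two hydroxyls, the C7=C8 olefin, which can slip to the tetrasubstituted C8=C9 position, and the allylic C9 stereocentre. The difficulty lies in setting the quaternary C10 in the absolute sense, with C5 and C9 relayed from it, and in keeping the olefin in place while an oxygen next to it is removed. The strategy rests on ring B as it stands: the C8 methyl, the C7=C8 olefin and the C10 methyl are the substitution pattern of 2,6-dimethyl-1,4-benzoquinone with carbonyls at C9 and C6, and C1–C4 with the C3 oxygen is a 2-oxygenated butadiene with one terminal methyl. Masking the C6 carbonyl as a ketal leaves the hindered C9 carbonyl as the only Lewis-basic carbonyl, and this fixes the orientation of the diene; the free quinone would be activated at its unhindered carbonyl and would orient the diene the other way round.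

## Retrosynthetic reasoning

**C15–O ester bond.** The last skeletal bond cut is the ester, which divides 34 into two fragments of similar size. Both hydroxyls of 34 are carried as silyl ethers in 33, so that fluoride, not hydrolysis, ends the synthesis. The partners are allylic alcohol 25 and the silyl-protected acid 32; the forward step is a carbodiimide esterification of a primary alcohol.

**C16–C17 of the acyl chain.** Acid 32 is cut in the middle into two C16 pieces, bromide 29 and bromo acid 27, both derived from hydroxy acid 26. The cut is made there because a single precursor then serves both halves, and the forward sp3–sp3 coupling of a Grignard reagent (30) with a primary bromide under copper catalysis tolerates the carboxylate (31).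

**C13=C14, C14–C15 and C11–C12 of the side chain.** The E trisubstituted allylic alcohol of 25 is traced to terminal alkyne 22, because syn carbometalation followed by a one-carbon electrophile sets the olefin geometry by mechanism. Alkyne 22 comes from 21 and this from iodide 20 by an SN2 reaction that forms C11–C12. No olefination of a methyl ketone, with its mixture of geometric isomers, is needed.

**C9–C11 and the C9 stereocentre.** Iodide 20 leads back to alcohol 19 and this to diene 17, in which C11 is an exocyclic methylene on C9. The forward hydroboration must deliver hydrogen to C9 anti to the axial C20 methyl. The diene comes from enone 16 by methylenation of the C9 carbonyl. Setting C9 by a kinetic addition avoids any equilibration of this allylic centre.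

**C6–O bond.** Enone 16 lacks the C6 oxygen that the cycloaddition brings in. It is put back as the axial acetate of 14, which sits gamma to the C9 carbonyl, so that reductive cleavage removes it while conjugation holds the olefin at C7=C8. Acetate 14 comes from 13 and 12, and these from trione 11 by one reduction that also creates the C3 stereocentre on the rigid trans-decalin.

**C5 configuration and the C1=C2 bond.** Trione 11 is traced to 10 (saturation of C1=C2) and 10 to ketal 8. Unmasking the C6 ketone makes C5–H the only acidic hydrogen of the molecule, so the cis fusion inherited from the cycloaddition can be corrected to trans.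

**C4 methyl.** The gem-dimethyl group of 8 is cut to enone 6, where C4 is the only enolisable position. Enone 6 comes from silyl enol ether 5 by dehydrogenation, which makes use of the enol ether instead of hydrolysing it.

**C1–C10 and C4–C5 (key disconnection).** Adduct 5 is cut across ring A into dienone 2 and diene 4. This is where the quaternary C10 is created and where absolute configuration enters; the forward step has to choose between the two enantiotopic faces of either enone olefin of 2.

**Precursors.** Dienone 2 arises in one step from phenol 1 by oxidative ketalisation, and diene 4 in one step from enone 3 by O-silylation, so nearly all risk sits in the cycloaddition.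

## Alternatives that were turned down

**Alternative 1:** The C9–C10 bond of 3-O-silyl-15-O-(4-methoxybenzyl)-ent-labda-7,13E-dien-20-oic acid A1 is cut by a retro-[3,3] shift. This leads to δ-lactone A2, whose carbonyl is C20, whose ring oxygen sits on C7 and which carries the complete E-alkenyl chain on C7.
- Forward key step: enolisation of A2 at C10, O-silylation and Ireland–Claisen rearrangement through the boat that the six-membered lactone enforces. This forms C9–C10, shifts the olefin to C7=C8 and turns the lactone into carbocyclic ring B.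
- For: one stereospecific event transfers the C7 carbinol configuration to both C9 and C10, creates the C7=C8 olefin in place, needs no oxygen excision at C6 and carries the finished side chain.
- Against: C20 arrives as a carboxyl on a neopentyl quaternary carbon and must be taken down to a methyl group in about three operations in the presence of two trisubstituted olefins. A2 needs three stereocentres and a trisubstituted vinyl carbinol before the key step. The ring-contractive rearrangement of a δ-lactone requires a strained boat with an axial alkenyl group.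
- Comparison: this alternative is stronger on C9, which a sigmatropic shift sets more surely than a hydroboration, and on convergence. The chosen strategy offers the C10 methyl at the right oxidation level from the start, a two-step access to the precursors and a catalytic asymmetric step.

**Alternative 2:** The C5–C10 and C8–C9 bonds of the trans-fused bicyclic C6=C7 triethylsilyl enol ether A3 (C9 methyl ester) are cut together. This gives the acyclic triene A4, methyl (2E,6R,8E,10Z)-6-(tert-butyldimethylsilyloxy)-3,7,7-trimethyl-10-(triethylsilyloxy)dodeca-2,8,10-trienoate.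
- Forward key step: thermal intramolecular Diels–Alder reaction of A4, closing rings A and B at once.
- For: two rings and four stereocentres form in one step, the trans fusion can arise directly without epimerisation, and C11 is present as an ester.
- Against: the dienophile is a β,β-disubstituted enoate that must form the quaternary C10, and the diene terminus C5 is neopentyl, so forcing conditions are needed. Facial and endo/exo control rest only on the C3 substituent of the tether. A4 needs an enantioselective synthesis and three defined olefins. After the cycloaddition the C7 ketone must be turned into the C7=C8 olefin through a regioselective enol triflate, and the epimerisable C9 ester must be homologated.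
- Comparison: the conversion of a C7 ketone into the olefin is arguably more direct than the C6 excision of the chosen route. The chosen strategy keeps the olefin untouched from the start, sets C10 by a catalyst and not by a remote centre, and reaches its cycloaddition partners in one step each.

**Alternative 3:** The C7–C8 and C9–C10 bonds of methyl 3-(tert-butyldimethylsilyloxy)-ent-drima-5,8-dien-11-oate A5 are cut. The fragments are the ring A diene A6, tert-butyl{[(1R)-3-ethenyl-2,2,4-trimethylcyclohex-3-en-1-yl]oxy}dimethylsilane, and methyl but-2-ynoate A7.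
- Forward key step: intermolecular Diels–Alder reaction of A6 with A7, closing ring B as a 1,4-cyclohexadiene.
- For: it is the most convergent plan, the orientation is favourable (unsubstituted diene terminus to the β-carbon of the ynoate), and C17 and C11 are delivered in place.
- Against: only C10 is created, under the influence of the remote C3 centre, while C4 shows a methyl to each face. The s-cis conformer of A6 is strained by the gem-dimethyl group and ynoates are sluggish dienophiles. A5 then needs a trans-selective reduction of C5=C6 and a deconjugation of the C8=C9 ester to C7=C8 with control of C9, so two of the four stereocentres are left to late, weakly biased steps.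
- Comparison: this alternative is shorter on paper. The chosen strategy sets C10 by catalyst control and relays C5, C3 and C9 from the axial C20 methyl of a rigid trans-decalin.

Key step: step 3

## Route

Assumption: the (R)-configured binaphthol ligand is taken to deliver the C10 configuration drawn for 5; if the sense of induction proved opposite, the (S)-ligand would be used with no other change.

Step 1
Reactants: 1 4-methoxy-2,6-dimethylphenol
Product: 2 4,4-dimethoxy-2,6-dimethylcyclohexa-2,5-dien-1-one
Conditions: PhI(OAc)2, MeOH, 0 → 25 °C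
Reagents that add atoms: methanol, CO
Why: Oxidative dearomatisation of a para-alkoxyphenol by the trivalent iodine reagent gives a phenoxonium ion that methanol traps at C4, the standard entry to quinone monoketals; no stereocentre is formed.

Step 2
Reactants: 3 pent-1-en-3-one
Product: 4 (Z)-3-(tert-butyldimethylsilyloxy)penta-1,3-diene
Conditions: TBSOTf, Et3N, Et2O, 0 °C
Reagents that add atoms: tert-butyldimethylsilyl trifluoromethanesulfonate, CC(C)(C)[Si](C)(C)OS(=O)(=O)C(F)(F)F
Why: Soft enolisation and O-silylation of an ethyl ketone favours the Z enol ether (methyl syn to oxygen), the isomer that can reach the s-cis diene geometry; the tert-butyldimethylsilyl group is chosen so that the enol ether survives the Lewis acid of step 3 and is intact for step 4.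

Step 3
Reactants: 2 4,4-dimethoxy-2,6-dimethylcyclohexa-2,5-dien-1-one; 4 (Z)-3-(tert-butyldimethylsilyloxy)penta-1,3-diene
Product: 5 (4aS,5R,8aR)-6-(tert-butyldimethylsilyloxy)-4,4-dimethoxy-2,5,8a-trimethyl-4a,5,8,8a-tetrahydronaphthalen-1(4H)-one
Conditions: (R)-1,1'-bi-2-naphthol (20 mol %), TiCl2(O-i-Pr)2 (20 mol %), 4 Å molecular sieves, CH2Cl2, −30 → 0 °C
Reagents that add atoms: none
Why: The tetravalent titanium binaphtholate binds the only carbonyl of 2 (C9) and lowers the LUMO of one enone; the diene adds in an asynchronous concerted [4+2] in which its silyloxy-polarised, methyl-bearing terminus C4 leads bond formation to the β-carbon C5 and C1 closes on the α-carbon C10. The closest known reaction type is the Lewis-acid-catalysed enantioselective Diels–Alder reaction of 1,4-quinone monoketals with 2-silyloxydienes. Ring A is the six-membered cycloadduct ring of an intermolecular suprafacial–suprafacial [4+2] (bonds C1–C10 and C4–C5), while ring B is carried in by 2. C10 is set by the catalyst, which has to select one of the two enantiotopic faces of either enone olefin. C5 follows from the suprafacial addition, so H5 is cis to the C20 methyl and the adduct is cis-fused. C4 follows from the endo transition state and the Z enol ether geometry (methyl trans to H5) and is erased in step 5. The step needs para orientation, secured by the single carbonyl and the silyloxy group acting in concert, and enantioface selection, which rests on the ligand. It also needs a single addition, which holds because the remaining enone of 5 is no longer cross-conjugated and is shielded by the ketal.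

Step 4
Reactants: 5 (4aS,5R,8aR)-6-(tert-butyldimethylsilyloxy)-4,4-dimethoxy-2,5,8a-trimethyl-4a,5,8,8a-tetrahydronaphthalen-1(4H)-one
Product: 6 (4aS,5R,8aR)-4,4-dimethoxy-2,5,8a-trimethyl-4a,5-dihydronaphthalene-1,6(4H,8aH)-dione
Conditions: Pd(OAc)2 (15 mol %), O2 (1 atm), DMSO, 50 °C
Reagents that add atoms: none
Why: Saegusa–Ito oxidation: the enol ether gives a divalent-palladium enolate at C2 and syn β-hydride elimination from C1 gives the C1=C2 enone; this unveils the C3 ketone and leaves C4 as the only enolisable position of ring A.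

Step 5
Reactants: 6 (4aS,5R,8aR)-4,4-dimethoxy-2,5,8a-trimethyl-4a,5-dihydronaphthalene-1,6(4H,8aH)-dione
Product: 8 (4aS,8aR)-4,4-dimethoxy-2,5,5,8a-tetramethyl-4a,5-dihydronaphthalene-1,6(4H,8aH)-dione, via lithium dienolate 7 (not isolated)
Conditions: LiN(i-Pr)2, THF, −78 °C; then MeI, DMPU, −78 → 0 °C
Reagents that add atoms: iodomethane, CI
Why: Deprotonation at the alpha-prime carbon C4, the only acidic C–H (C2 is vinylic, C10 quaternary, and ring B cannot enolise while C6 is a ketal), gives cross-conjugated dienolate 7; C-methylation builds the gem-dimethyl group and removes the C4 stereocentre.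

Step 6
Reactants: 8 (4aS,8aR)-4,4-dimethoxy-2,5,5,8a-tetramethyl-4a,5-dihydronaphthalene-1,6(4H,8aH)-dione
Product: 10 (4aR,8aR)-2,5,5,8a-tetramethyl-4a,8a-dihydronaphthalene-1,4,6(5H)-trione, via cis-fused trione 9 (not isolated)
Conditions: 1 M aq. HCl, THF, 25 °C; then DBU (0.5 equiv), CH2Cl2, 25 °C
Reagents that add atoms: water, O
Why: Acid hydrolysis of the allylic ketal frees the C6 ketone; C5–H is then the only acidic hydrogen in the molecule, and base-mediated enolisation equilibrates the ring fusion to the trans isomer (H5 anti to the C20 methyl) without touching C10. The step is placed before the hydrogenation so that ring A offers no second enolisable site.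

Step 7
Reactants: 10 (4aR,8aR)-2,5,5,8a-tetramethyl-4a,8a-dihydronaphthalene-1,4,6(5H)-trione
Product: 11 (4aR,8aR)-2,5,5,8a-tetramethyl-4a,7,8,8a-tetrahydronaphthalene-1,4,6(5H)-trione
Conditions: H2 (1 atm), RhCl(PPh3)3 (5 mol %), benzene/EtOH, 25 °C
Reagents that add atoms: none
Why: Homogeneous hydrogenation with the monovalent rhodium complex reduces the cis-disubstituted C1=C2 bond and spares the trisubstituted C7=C8 bond of the ene-dione; no stereocentre is formed.

Step 8
Reactants: 11 (4aR,8aR)-2,5,5,8a-tetramethyl-4a,7,8,8a-tetrahydronaphthalene-1,4,6(5H)-trione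
Product: 12 (4S,4aR,6R,8aR)-4,6-dihydroxy-2,5,5,8a-tetramethyl-4a,5,6,7,8,8a-hexahydronaphthalen-1(4H)-one
Conditions: NaBH4 (about two hydride equivalents), CeCl3·7H2O, MeOH/CH2Cl2, −78 °C
Reagents that add atoms: none
Why: Luche 1,2-reduction: hydride adds axially to the C3 ketone of the rigid trans-decalin to give the equatorial alcohol, as is usual for 4,4-dimethyl-3-ketones, and to the C6 carbonyl from the face opposite the axial C4 and C10 methyls, giving the axial alcohol. The C9 carbonyl, flanked by quaternary C10 and the C8 methyl, should react last and is spared by limiting the hydride.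

Step 9
Reactants: 12 (4S,4aR,6R,8aR)-4,6-dihydroxy-2,5,5,8a-tetramethyl-4a,5,6,7,8,8a-hexahydronaphthalen-1(4H)-one
Product: 13 (4S,4aR,6R,8aR)-6-(tert-butyldimethylsilyloxy)-4-hydroxy-2,5,5,8a-tetramethyl-4a,5,6,7,8,8a-hexahydronaphthalen-1(4H)-one
Conditions: TBSCl, imidazole, DMF, 25 °C
Reagents that add atoms: tert-butyldimethylsilyl chloride, CC(C)(C)[Si](C)(C)Cl
Why: Silylation distinguishes the equatorial C3 hydroxyl from the C6 hydroxyl, which is axial and syn to two methyl groups and therefore far less accessible.

Step 10
Reactants: 13 (4S,4aR,6R,8aR)-6-(tert-butyldimethylsilyloxy)-4-hydroxy-2,5,5,8a-tetramethyl-4a,5,6,7,8,8a-hexahydronaphthalen-1(4H)-one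
Product: 14 (1S,4aR,7R,8aR)-7-(tert-butyldimethylsilyloxy)-3,4a,8,8-tetramethyl-4-oxo-1,4,4a,5,6,7,8,8a-octahydronaphthalen-1-yl acetate
Conditions: Ac2O, DMAP, Et3N, ClCH2CH2Cl, 60 °C
Reagents that add atoms: acetic anhydride, CC(=O)OC(C)=O
Why: DMAP-catalysed acylation under forcing conditions esterifies the hindered axial allylic alcohol and turns the C6 oxygen into a leaving group gamma to the C9 carbonyl.

Step 11
Reactants: 14 (1S,4aR,7R,8aR)-7-(tert-butyldimethylsilyloxy)-3,4a,8,8-tetramethyl-4-oxo-1,4,4a,5,6,7,8,8a-octahydronaphthalen-1-yl acetate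
Product: 16 (4aR,6R,8aR)-6-(tert-butyldimethylsilyloxy)-2,5,5,8a-tetramethyl-4a,5,6,7,8,8a-hexahydronaphthalen-1(4H)-one, via deconjugated enone 15 (not isolated)
Conditions: SmI2 (2.5 equiv), THF/MeOH, −78 °C; then DBU, CH2Cl2, 25 °C
Reagents that add atoms: none
Why: Two-electron reduction of the enone by divalent samarium expels the axial gamma-acetate (vinylogous cleavage of an alpha-acyloxy ketone) and gives a dienolate that protonates mainly at C8 (15). DBU then returns the olefin to conjugation at C7=C8, so the C6 oxygen is excised without a net shift of the double bond.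

Step 12
Reactants: 16 (4aR,6R,8aR)-6-(tert-butyldimethylsilyloxy)-2,5,5,8a-tetramethyl-4a,5,6,7,8,8a-hexahydronaphthalen-1(4H)-one
Product: 17 tert-butyldimethyl{[(2R,4aR,8aS)-1,1,4a,6-tetramethyl-5-methylidene-1,2,3,4,4a,5,8,8a-octahydronaphthalen-2-yl]oxy}silane
Conditions: Ph3PCH3Br, KOt-Bu, toluene, 90 °C
Reagents that add atoms: methyltriphenylphosphonium bromide, C[P+](c1ccccc1)(c1ccccc1)c1ccccc1.[Br-]
Why: Wittig methylenation; the carbonyl has no alpha-hydrogen, so the small ylide adds to the hindered C9 ketone and heating drives the collapse of the oxaphosphetane.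

Step 13
Reactants: 17 tert-butyldimethyl{[(2R,4aR,8aS)-1,1,4a,6-tetramethyl-5-methylidene-1,2,3,4,4a,5,8,8a-octahydronaphthalen-2-yl]oxy}silane
Product: 19 [(1R,4aS,6R,8aR)-6-(tert-butyldimethylsilyloxy)-2,5,5,8a-tetramethyl-1,4,4a,5,6,7,8,8a-octahydronaphthalen-1-yl]methanol, via B-alkyl-9-borabicyclononane 18 (not isolated)
Conditions: 9-borabicyclo[3.3.1]nonane (9-BBN), THF, 25 → 60 °C; then NaOH, H2O2, 0 → 25 °C
Reagents that add atoms: hydrogen peroxide, OO
Why: Hydroboration places boron on the terminal C11 of the diene and hydrogen on C9 from the face opposite the axial C20 methyl, so C11 ends cis to C20 as in the target; oxidation with retention gives the primary alcohol.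

Step 14
Reactants: 19 [(1R,4aS,6R,8aR)-6-(tert-butyldimethylsilyloxy)-2,5,5,8a-tetramethyl-1,4,4a,5,6,7,8,8a-octahydronaphthalen-1-yl]methanol
Product: 20 tert-butyl{[(2R,4aR,5R,8aS)-5-(iodomethyl)-1,1,4a,6-tetramethyl-1,2,3,4,4a,5,8,8a-octahydronaphthalen-2-yl]oxy}dimethylsilane
Conditions: I2, PPh3, imidazole, CH2Cl2, 0 → 25 °C
Reagents that add atoms: iodine, II
Why: Appel-type iodination of a primary alcohol through the alkoxyphosphonium salt; the neutral conditions leave the homoallylic olefin and the silyl ether untouched.

Step 15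
Reactants: 20 tert-butyl{[(2R,4aR,5R,8aS)-5-(iodomethyl)-1,1,4a,6-tetramethyl-1,2,3,4,4a,5,8,8a-octahydronaphthalen-2-yl]oxy}dimethylsilane
Product: 21 tert-butyldimethyl{[(2R,4aS,5R,8aS)-1,1,4a,6-tetramethyl-5-[4-(trimethylsilyl)but-3-yn-1-yl]-1,2,3,4,4a,5,8,8a-octahydronaphthalen-2-yl]oxy}silane
Conditions: 1-(trimethylsilyl)prop-1-yne, n-BuLi, THF, −78 °C; then 20, DMPU, −78 → 0 °C
Reagents that add atoms: 1-(trimethylsilyl)prop-1-yne, CC#C[Si](C)(C)C
Why: SN2 alkylation of the primary iodide by the lithiated propyne forms C11–C12; the silyl cap steers the ambident anion to react at its propargylic carbon.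

Step 16
Reactants: 21 tert-butyldimethyl{[(2R,4aS,5R,8aS)-1,1,4a,6-tetramethyl-5-[4-(trimethylsilyl)but-3-yn-1-yl]-1,2,3,4,4a,5,8,8a-octahydronaphthalen-2-yl]oxy}silane
Product: 22 {[(2R,4aS,5R,8aS)-5-(but-3-yn-1-yl)-1,1,4a,6-tetramethyl-1,2,3,4,4a,5,8,8a-octahydronaphthalen-2-yl]oxy}(tert-butyl)dimethylsilane
Conditions: K2CO3, MeOH/THF, 25 °C
Reagents that add atoms: none
Why: Base-mediated methanolysis cleaves the alkynyl C–Si bond; the hindered secondary silyl ether is stable under these conditions.

Step 17
Reactants: 22 {[(2R,4aS,5R,8aS)-5-(but-3-yn-1-yl)-1,1,4a,6-tetramethyl-1,2,3,4,4a,5,8,8a-octahydronaphthalen-2-yl]oxy}(tert-butyl)dimethylsilane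
Product: 25 (E)-5-[(1R,4aS,6R,8aS)-6-(tert-butyldimethylsilyloxy)-2,5,5,8a-tetramethyl-1,4,4a,5,6,7,8,8a-octahydronaphthalen-1-yl]-3-methylpent-2-en-1-ol, via alkenyl(dimethyl)alane 23 (not isolated), via lithium butyl(dimethyl)alkenylalanate 24 (not isolated)
Conditions: AlMe3, Cp2ZrCl2 (25 mol %), CH2Cl2, 0 → 25 °C; then n-BuLi, (CH2O)n, THF, −78 → 25 °C
Reagents that add atoms: trimethylaluminium, C[Al](C)C; paraformaldehyde (as formaldehyde), C=O
Why: Zirconium-catalysed carboalumination (Negishi) adds methyl and aluminium syn across the terminal alkyne with methyl on C13, which fixes the E geometry of C13=C14; the derived alanate adds to formaldehyde with retention and installs C15.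

Step 18
Reactants: 26 16-hydroxyhexadecanoic acid
Product: 27 16-bromohexadecanoic acid
Conditions: 48% aq. HBr, AcOH, H2SO4 (cat.), reflux
Reagents that add atoms: hydrogen bromide, Br
Why: Acid-promoted SN2 substitution of the protonated primary alcohol by bromide; any oligo-ester formed on the way is cleaved in the same medium.

Step 19
Reactants: 27 16-bromohexadecanoic acid
Product: 28 16-bromohexadecan-1-ol
Conditions: BH3·THF, THF, 0 → 25 °C
Reagents that add atoms: none
Why: Borane reduces the carboxylic acid through the acyloxyborane and does not touch the primary alkyl bromide.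

Step 20
Reactants: 28 16-bromohexadecan-1-ol
Product: 29 [(16-bromohexadecyl)oxy](tert-butyl)dimethylsilane
Conditions: TBSCl, imidazole, CH2Cl2, 25 °C
Reagents that add atoms: tert-butyldimethylsilyl chloride, CC(C)(C)[Si](C)(C)Cl
Why: Standard silylation of a primary alcohol gives a group that withstands Grignard formation and is removed with the C3 ether at the end.

Step 21
Reactants: 29 [(16-bromohexadecyl)oxy](tert-butyl)dimethylsilane; 27 16-bromohexadecanoic acid
Product: 32 32-(tert-butyldimethylsilyloxy)dotriacontanoic acid, via Grignard reagent 30 (not isolated), via chloromagnesium carboxylate 31 (not isolated)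
Conditions: 29, Mg, THF, 40 °C; separately 27, MeMgCl (1 equiv), THF, −20 °C; combine, Li2CuCl4 (3 mol %), THF, −20 → 25 °C; cold dilute aq. HCl work-up
Reagents that add atoms: none
Why: Copper-catalysed cross-coupling of a primary alkyl Grignard reagent with a primary alkyl bromide joins the two C16 units at C16–C17; the acid partner is masked as its magnesium carboxylate, which the Grignard reagent does not attack at this temperature.

Step 22
Reactants: 25 (E)-5-[(1R,4aS,6R,8aS)-6-(tert-butyldimethylsilyloxy)-2,5,5,8a-tetramethyl-1,4,4a,5,6,7,8,8a-octahydronaphthalen-1-yl]-3-methylpent-2-en-1-ol; 32 32-(tert-butyldimethylsilyloxy)dotriacontanoic acid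
Product: 33 (E)-5-[(1R,4aS,6R,8aS)-6-(tert-butyldimethylsilyloxy)-2,5,5,8a-tetramethyl-1,4,4a,5,6,7,8,8a-octahydronaphthalen-1-yl]-3-methylpent-2-en-1-yl 32-(tert-butyldimethylsilyloxy)dotriacontanoate
Conditions: DCC, DMAP (cat.), CH2Cl2, 25 °C
Reagents that add atoms: none
Why: Steglich esterification of an unhindered primary allylic alcohol under neutral conditions, with no risk to the olefins or silyl ethers.

Step 23
Reactants: 33 (E)-5-[(1R,4aS,6R,8aS)-6-(tert-butyldimethylsilyloxy)-2,5,5,8a-tetramethyl-1,4,4a,5,6,7,8,8a-octahydronaphthalen-1-yl]-3-methylpent-2-en-1-yl 32-(tert-butyldimethylsilyloxy)dotriacontanoate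
Product: 34 (E)-5-[(1R,4aS,6R,8aS)-6-hydroxy-2,5,5,8a-tetramethyl-1,4,4a,5,6,7,8,8a-octahydronaphthalen-1-yl]-3-methylpent-2-en-1-yl 32-hydroxydotriacontanoate (CNP0253650.1)
Conditions: HF·pyridine, pyridine/THF, 0 → 25 °C
Reagents that add atoms: none
Why: Fluoride-driven cleavage of both silyl ethers under buffered, non-hydrolytic conditions leaves the allylic ester intact; no stereocentre is affected.

## Compound list

1 | 4-methoxy-2,6-dimethylphenol | COc1cc(C)c(O)c(C)c1 | starting material
2 | 4,4-dimethoxy-2,6-dimethylcyclohexa-2,5-dien-1-one | CC1=CC(OC)(OC)C=C(C)C1=O | intermediate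
3 | pent-1-en-3-one | CCC(=O)C=C | starting material
4 | (Z)-3-(tert-butyldimethylsilyloxy)penta-1,3-diene | C/C=C(\O[Si](C)(C)C(C)(C)C)C=C | intermediate
5 | (4aS,5R,8aR)-6-(tert-butyldimethylsilyloxy)-4,4-dimethoxy-2,5,8a-trimethyl-4a,5,8,8a-tetrahydronaphthalen-1(4H)-one (cis-fused endo adduct) | CC1=CC(OC)(OC)[C@H]2[C@@H](C)C(O[Si](C)(C)C(C)(C)C)=CC[C@@]2(C)C1=O | intermediate
6 | (4aS,5R,8aR)-4,4-dimethoxy-2,5,8a-trimethyl-4a,5-dihydronaphthalene-1,6(4H,8aH)-dione | CC1=CC(OC)(OC)[C@H]2[C@@H](C)C(=O)C=C[C@@]2(C)C1=O | intermediate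
7 | lithium dienolate of 6 (C3–O–Li, C3=C4) | CC1=CC(OC)(OC)[C@H]2C(C)=C(O[Li])C=C[C@@]2(C)C1=O | intermediate
8 | (4aS,8aR)-4,4-dimethoxy-2,5,5,8a-tetramethyl-4a,5-dihydronaphthalene-1,6(4H,8aH)-dione | CC1=CC(OC)(OC)[C@H]2C(C)(C)C(=O)C=C[C@@]2(C)C1=O | intermediate
9 | (4aS,8aR)-2,5,5,8a-tetramethyl-4a,8a-dihydronaphthalene-1,4,6(5H)-trione (cis-fused) | CC1=CC(=O)[C@H]2C(C)(C)C(=O)C=C[C@@]2(C)C1=O | intermediate
10 | (4aR,8aR)-2,5,5,8a-tetramethyl-4a,8a-dihydronaphthalene-1,4,6(5H)-trione (trans-fused) | CC1=CC(=O)[C@@H]2C(C)(C)C(=O)C=C[C@@]2(C)C1=O | intermediate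
11 | (4aR,8aR)-2,5,5,8a-tetramethyl-4a,7,8,8a-tetrahydronaphthalene-1,4,6(5H)-trione | CC1=CC(=O)[C@@H]2C(C)(C)C(=O)CC[C@@]2(C)C1=O | intermediate
12 | (4S,4aR,6R,8aR)-4,6-dihydroxy-2,5,5,8a-tetramethyl-4a,5,6,7,8,8a-hexahydronaphthalen-1(4H)-one | CC1=C[C@H](O)[C@@H]2C(C)(C)[C@H](O)CC[C@@]2(C)C1=O | intermediate
13 | (4S,4aR,6R,8aR)-6-(tert-butyldimethylsilyloxy)-4-hydroxy-2,5,5,8a-tetramethyl-4a,5,6,7,8,8a-hexahydronaphthalen-1(4H)-one | CC1=C[C@H](O)[C@@H]2C(C)(C)[C@H](O[Si](C)(C)C(C)(C)C)CC[C@@]2(C)C1=O | intermediate
14 | (1S,4aR,7R,8aR)-7-(tert-butyldimethylsilyloxy)-3,4a,8,8-tetramethyl-4-oxo-1,4,4a,5,6,7,8,8a-octahydronaphthalen-1-yl acetate | CC1=C[C@H](OC(C)=O)[C@@H]2C(C)(C)[C@H](O[Si](C)(C)C(C)(C)C)CC[C@@]2(C)C1=O | intermediate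
15 | (4aR,6R,8aR)-6-(tert-butyldimethylsilyloxy)-2,5,5,8a-tetramethyl-4a,5,6,7,8,8a-hexahydronaphthalen-1(2H)-one (C2 epimers, olefin at C3=C4) | CC1C=C[C@@H]2C(C)(C)[C@H](O[Si](C)(C)C(C)(C)C)CC[C@@]2(C)C1=O | intermediate
16 | (4aR,6R,8aR)-6-(tert-butyldimethylsilyloxy)-2,5,5,8a-tetramethyl-4a,5,6,7,8,8a-hexahydronaphthalen-1(4H)-one | CC1=CC[C@@H]2C(C)(C)[C@H](O[Si](C)(C)C(C)(C)C)CC[C@@]2(C)C1=O | intermediate
17 | tert-butyldimethyl{[(2R,4aR,8aS)-1,1,4a,6-tetramethyl-5-methylidene-1,2,3,4,4a,5,8,8a-octahydronaphthalen-2-yl]oxy}silane | CC1=CC[C@@H]2C(C)(C)[C@H](O[Si](C)(C)C(C)(C)C)CC[C@@]2(C)C1=C | intermediate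
18 | B-alkyl-9-borabicyclo[3.3.1]nonane from 17 (boron on C11, configuration at C9 as in 19) | CC1=CC[C@@H]2C(C)(C)[C@H](O[Si](C)(C)C(C)(C)C)CC[C@@]2(C)[C@@H]1CB1C2CCCC1CCC2 | intermediate
19 | [(1R,4aS,6R,8aR)-6-(tert-butyldimethylsilyloxy)-2,5,5,8a-tetramethyl-1,4,4a,5,6,7,8,8a-octahydronaphthalen-1-yl]methanol | CC1=CC[C@@H]2C(C)(C)[C@H](O[Si](C)(C)C(C)(C)C)CC[C@@]2(C)[C@@H]1CO | intermediate
20 | tert-butyl{[(2R,4aR,5R,8aS)-5-(iodomethyl)-1,1,4a,6-tetramethyl-1,2,3,4,4a,5,8,8a-octahydronaphthalen-2-yl]oxy}dimethylsilane | CC1=CC[C@@H]2C(C)(C)[C@H](O[Si](C)(C)C(C)(C)C)CC[C@@]2(C)[C@@H]1CI | intermediate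
21 | tert-butyldimethyl{[(2R,4aS,5R,8aS)-1,1,4a,6-tetramethyl-5-[4-(trimethylsilyl)but-3-yn-1-yl]-1,2,3,4,4a,5,8,8a-octahydronaphthalen-2-yl]oxy}silane | CC1=CC[C@@H]2C(C)(C)[C@H](O[Si](C)(C)C(C)(C)C)CC[C@@]2(C)[C@@H]1CCC#C[Si](C)(C)C | intermediate
22 | {[(2R,4aS,5R,8aS)-5-(but-3-yn-1-yl)-1,1,4a,6-tetramethyl-1,2,3,4,4a,5,8,8a-octahydronaphthalen-2-yl]oxy}(tert-butyl)dimethylsilane | CC1=CC[C@@H]2C(C)(C)[C@H](O[Si](C)(C)C(C)(C)C)CC[C@@]2(C)[C@@H]1CCC#C | intermediate
23 | (E)-alkenyl(dimethyl)alane from 22 (aluminium on C14, methyl on C13) | CC1=CC[C@@H]2C(C)(C)[C@H](O[Si](C)(C)C(C)(C)C)CC[C@@]2(C)[C@@H]1CC/C(C)=C/[Al](C)C | intermediate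
24 | lithium butyl(dimethyl)[(E)-alkenyl]alanate from 23 | CC1=CC[C@@H]2C(C)(C)[C@H](O[Si](C)(C)C(C)(C)C)CC[C@@]2(C)[C@@H]1CC/C(C)=C/[Al-](C)(C)CCCC.[Li+] | intermediate
25 | (E)-5-[(1R,4aS,6R,8aS)-6-(tert-butyldimethylsilyloxy)-2,5,5,8a-tetramethyl-1,4,4a,5,6,7,8,8a-octahydronaphthalen-1-yl]-3-methylpent-2-en-1-ol | CC1=CC[C@@H]2C(C)(C)[C@H](O[Si](C)(C)C(C)(C)C)CC[C@@]2(C)[C@@H]1CC/C(C)=C/CO | intermediate
26 | 16-hydroxyhexadecanoic acid | OCCCCCCCCCCCCCCCC(=O)O | starting material
27 | 16-bromohexadecanoic acid | BrCCCCCCCCCCCCCCCC(=O)O | intermediate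
28 | 16-bromohexadecan-1-ol | BrCCCCCCCCCCCCCCCCO | intermediate
29 | [(16-bromohexadecyl)oxy](tert-butyl)dimethylsilane | BrCCCCCCCCCCCCCCCCO[Si](C)(C)C(C)(C)C | intermediate
30 | [16-(tert-butyldimethylsilyloxy)hexadecyl]magnesium bromide | Br[Mg]CCCCCCCCCCCCCCCCO[Si](C)(C)C(C)(C)C | intermediate
31 | chloromagnesium 16-bromohexadecanoate | [O-]C(=O)CCCCCCCCCCCCCCCBr.[Mg+2].[Cl-] | intermediate
32 | 32-(tert-butyldimethylsilyloxy)dotriacontanoic acid | OC(=O)CCCCCCCCCCCCCCCCCCCCCCCCCCCCCCCO[Si](C)(C)C(C)(C)C | intermediate
33 | (E)-5-[(1R,4aS,6R,8aS)-6-(tert-butyldimethylsilyloxy)-2,5,5,8a-tetramethyl-1,4,4a,5,6,7,8,8a-octahydronaphthalen-1-yl]-3-methylpent-2-en-1-yl 32-(tert-butyldimethylsilyloxy)dotriacontanoate | CC1=CC[C@@H]2C(C)(C)[C@H](O[Si](C)(C)C(C)(C)C)CC[C@@]2(C)[C@@H]1CC/C(C)=C/COC(=O)CCCCCCCCCCCCCCCCCCCCCCCCCCCCCCCO[Si](C)(C)C(C)(C)C | intermediate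
34 | (E)-5-[(1R,4aS,6R,8aS)-6-hydroxy-2,5,5,8a-tetramethyl-1,4,4a,5,6,7,8,8a-octahydronaphthalen-1-yl]-3-methylpent-2-en-1-yl 32-hydroxydotriacontanoate | CC1=CC[C@@H]2C(C)(C)[C@H](O)CC[C@@]2(C)[C@@H]1CC/C(C)=C/COC(=O)CCCCCCCCCCCCCCCCCCCCCCCCCCCCCCCO | target

## Step count and least certain steps

Total: 23 steps. Longest linear sequence: 18 steps (steps 1, 3 to 17, 22 and 23); steps 2 and 18 to 21 are side branches.

**Step 3 (key step).** Three things may go wrong.
- The dienophile carries a methyl on the reacting α-carbon and a ketal next to the β-carbon, so the catalysed cycloaddition may be too slow.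
- The Lewis acid may ionise the dimethyl ketal or open a stepwise Mukaiyama–Michael path. This would cost the silyl enol ether and, if ring closure were no longer stereospecific, would erode the link between C5 and C10.
- The catalyst may discriminate poorly between the two enantiotopic faces of either enone olefin, because the carbonyl has no α-hydrogen to organise its binding.

Fallback: 2 and 4 are combined without catalyst under about 13 kbar in CH2Cl2 at 25 °C. The single carbonyl still dictates the same orientation and the endo, cis-fused mode, and no Lewis acid threatens the ketal. The product is the racemate, that is 5 together with its enantiomer, the (4aR,5S,8aS)-adduct F1. The two are separated by preparative chromatography on a polysaccharide-based chiral stationary phase, and 5 re-enters the route at step 4.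

**Step 6.** The equilibrium between the cis- and trans-fused triones may not lie far enough on the trans side. The C4 axial methyl meets a C10 substituent in either isomer, and ring B is flattened by four sp2 carbons, so the energy gap cannot be predicted with confidence.

Fallback: kinetic instead of thermodynamic control. Trione 9 is isolated after the acid treatment and deprotonated with KN(SiMe3)2 in THF at −78 °C to the potassium dienolate F2. This is added to a cold solution of 2,6-di-tert-butyl-4-methylphenol. The bulky proton source should reach C5 only from the face opposite the pseudoaxial C20 methyl and give 10, where the route continues.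

**Step 8.** Hydride may fail to distinguish the C6 and C9 carbonyls of the ene-dione, since both are hindered (C6 by the C4 methyls, C9 by C10 and the C8 methyl). Over-reduction at C9 or conjugate reduction would result.

Fallback: over-reduce and re-oxidise. Trione 11 is reduced exhaustively with excess NaBH4 and CeCl3·7H2O at 0 °C to the (1R,4S,4aR,6R,8aR)-triol F3, in which the C9 hydroxyl is pseudoequatorial and the C6 hydroxyl axial. Activated MnO2 in CH2Cl2 should then oxidise only the C9 allylic alcohol, whose C–H bond is aligned with the olefin, and return diol 12.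

**Step 13.** Hydroboration of the hindered, conjugated exocyclic diene may be slow, and facial selectivity at C9 rests on the C20 methyl alone. Addition from the wrong face would give the C9 epimer.

Fallback: set C9 by protonation instead of hydroboration. Enone 16 is treated with Ph3P=CHOMe (from Ph3PCH2OMe Cl and KOt-Bu) to give the dienyl methyl ether F4. Two-phase hydrolysis with aqueous formic acid at 0 °C protonates C9 from the face opposite C20 and gives the β,γ-unsaturated aldehyde F5. This is reduced at once with NaBH4 to alcohol 19, before epimerisation or conjugation can set in.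

**Step 15.** Substitution at C11 is slowed by the branched C9 next to quaternary C10, while C9–H is tertiary and allylic. E2 elimination back to diene 17 may therefore compete with alkylation by the basic propargyl anion.

Fallback: reverse the polarity. Iodide 20 is converted with t-BuLi (2 equiv, Et2O/pentane, −78 °C) into the primary organolithium F6. This opens oxirane in the presence of BF3·OEt2 to give the two-carbon-extended alcohol F7. Oxidation with Dess–Martin periodinane gives aldehyde F8, and Ohira–Bestmann homologation (dimethyl (1-diazo-2-oxopropyl)phosphonate, K2CO3, MeOH) returns terminal alkyne 22.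

## Further compounds

F1 | step 3 | (4aR,5S,8aS)-6-(tert-butyldimethylsilyloxy)-4,4-dimethoxy-2,5,8a-trimethyl-4a,5,8,8a-tetrahydronaphthalen-1(4H)-one (enantiomer of 5) | CC1=CC(OC)(OC)[C@@H]2[C@H](C)C(O[Si](C)(C)C(C)(C)C)=CC[C@]2(C)C1=O
F2 | step 6 | potassium dienolate of 9 (C5=C6–O–K) | CC1=CC([O-])=C2C(C)(C)C(=O)C=C[C@@]2(C)C1=O.[K+]
F3 | step 8 | (1R,4S,4aR,6R,8aR)-2,5,5,8a-tetramethyl-1,4,4a,5,6,7,8,8a-octahydronaphthalene-1,4,6-triol | CC1=C[C@H](O)[C@@H]2C(C)(C)[C@H](O)CC[C@@]2(C)[C@@H]1O
F4 | step 13 | dienyl methyl ether of 16 (C9=C11–OMe, olefin geometry not defined) | CC1=CC[C@@H]2C(C)(C)[C@H](O[Si](C)(C)C(C)(C)C)CC[C@@]2(C)C1=COC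
F5 | step 13 | C11 aldehyde with the C9 configuration of 19 | CC1=CC[C@@H]2C(C)(C)[C@H](O[Si](C)(C)C(C)(C)C)CC[C@@]2(C)[C@@H]1C=O
F6 | step 15 | C11 organolithium from 20 | CC1=CC[C@@H]2C(C)(C)[C@H](O[Si](C)(C)C(C)(C)C)CC[C@@]2(C)[C@@H]1C[Li]
F7 | step 15 | 3-[(1R,4aS,6R,8aS)-6-(tert-butyldimethylsilyloxy)-2,5,5,8a-tetramethyl-1,4,4a,5,6,7,8,8a-octahydronaphthalen-1-yl]propan-1-ol | CC1=CC[C@@H]2C(C)(C)[C@H](O[Si](C)(C)C(C)(C)C)CC[C@@]2(C)[C@@H]1CCCO
F8 | step 15 | 3-[(1R,4aS,6R,8aS)-6-(tert-butyldimethylsilyloxy)-2,5,5,8a-tetramethyl-1,4,4a,5,6,7,8,8a-octahydronaphthalen-1-yl]propanal | CC1=CC[C@@H]2C(C)(C)[C@H](O[Si](C)(C)C(C)(C)C)CC[C@@]2(C)[C@@H]1CCC=O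
A1 | alternative 1 | 3-O-(tert-butyldimethylsilyl)-15-O-(4-methoxybenzyl)-ent-labda-7,13E-dien-20-oic acid | CC1=CC[C@@H]2C(C)(C)[C@H](O[Si](C)(C)C(C)(C)C)CC[C@@]2(C(=O)O)[C@@H]1CC/C(C)=C/COCc1ccc(OC)cc1
A2 | alternative 1 | 6-(tert-butyldimethylsilyloxy)-3-[(2E,6E)-8-(4-methoxybenzyloxy)-6-methylocta-2,6-dien-2-yl]-5,5-dimethyloctahydro-1H-isochromen-1-one (alkenyl group cis to H-4a; C-8a is enolised in the reaction and left undefined) | O=C1O[C@@H](/C(C)=C/CC/C(C)=C/COCc2ccc(OC)cc2)C[C@@H]2C(C)(C)[C@H](O[Si](C)(C)C(C)(C)C)CCC12
A3 | alternative 2 | trans-fused bicyclic C6=C7 triethylsilyl enol ether with the C9 methyl ester | C[C@@H]1C(O[Si](CC)(CC)CC)=C[C@@H]2C(C)(C)[C@H](O[Si](C)(C)C(C)(C)C)CC[C@@]2(C)[C@@H]1C(=O)OC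
A4 | alternative 2 | methyl (2E,6R,8E,10Z)-6-(tert-butyldimethylsilyloxy)-3,7,7-trimethyl-10-(triethylsilyloxy)dodeca-2,8,10-trienoate | COC(=O)/C=C(\C)CC[C@@H](O[Si](C)(C)C(C)(C)C)C(C)(C)/C=C/C(O[Si](CC)(CC)CC)=C/C
A5 | alternative 3 | methyl 3-(tert-butyldimethylsilyloxy)-ent-drima-5,8-dien-11-oate | CC1=C(C(=O)OC)[C@]2(C)CC[C@@H](O[Si](C)(C)C(C)(C)C)C(C)(C)C2=CC1
A6 | alternative 3 | tert-butyl{[(1R)-3-ethenyl-2,2,4-trimethylcyclohex-3-en-1-yl]oxy}dimethylsilane | C=CC1=C(C)CC[C@@H](O[Si](C)(C)C(C)(C)C)C1(C)C
A7 | alternative 3 | methyl but-2-ynoate | CC#CC(=O)OC
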